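**Assumptions (one line each)**
- The single stereocentre in the target SMILES is C2 of the flavanone and works out as (2S).
- 5,7-Dihydroxychromone is bought as a catalogue compound (it can otherwise be made from 2,4,6-trihydroxyacetophenone).
- The facial sense of the key Rh step is assigned by analogy with the Hayashi model for cyclic enones, not from a direct precedent on this substrate; it must be confirmed on the first run (chiral HPLC against racemate, CD), and the (R)-ligand used if the sense is reversed.

## Retrosynthetic overview
1. The obvious chalcone (Claisen–Schmidt, then oxa-Michael) route is avoided; instead the C2–C1' aryl–carbon bond is cut.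
2. Key step: Rh-catalysed enantioselective 1,4-addition of a chromenyl boronic acid to a preformed 5,7-dioxygenated chromone. This joins the two halves and sets C2 (S) in the same step.
3. The boronic acid comes from an 8-bromo-2,2-dimethyl-2H-chromene, made from 4-bromoresorcinol by aryl propargyl ether Claisen rearrangement; the bromine blocks one ortho position and later becomes boron.
4. Ring order: the pyranone ring is bought in the chromone; the B-ring 2H-pyran is formed in step 3; no ring is formed in the key step.
5. All three phenols are carried as TIPS ethers and removed in one buffered fluoride step.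

## Route

**Step 1**
Reactants: 1, 4-bromoresorcinol (4-bromobenzene-1,3-diol)
Product: 2, 2-bromo-5-(triisopropylsilyloxy)phenol
Conditions: TIPSCl (1.0 equiv), imidazole, CH2Cl2/DMF, −20 → 0 °C
Reagents that add atoms: triisopropylsilyl chloride, CC(C)[Si](Cl)(C(C)C)C(C)C
Why: Regioselective phenol silylation; the bulky silyl chloride takes the unhindered OH para to Br and leaves the OH ortho to Br free (regiochemistry to be confirmed by NOE/HMBC).

**Step 2**
Reactants: 2, 2-bromo-5-(triisopropylsilyloxy)phenol; 3, 3-chloro-3-methylbut-1-yne
Product: 4, 1-bromo-2-[(2-methylbut-3-yn-2-yl)oxy]-4-(triisopropylsilyloxy)benzene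
Conditions: 3 (1.5 equiv), DBU, CuCl2·2H2O (1 mol %), dry MeCN, 0 °C → rt
Reagents that add atoms: none (all atoms from 2 and 3)
Why: Cu-catalysed O-propargylation of a phenol with a tertiary propargyl chloride (Godfrey conditions), which works on ortho-substituted phenols and is mild enough for the aryl TIPS ether.

**Step 3**
Reactants: 4, the aryl 1,1-dimethylpropargyl ether
Product: 5, 8-bromo-2,2-dimethyl-5-(triisopropylsilyloxy)-2H-chromene
Conditions: PhNEt2, 180 °C, 3 h
Reagents that add atoms: none
Why: Aromatic propargyl Claisen rearrangement, then 1,5-H shift and 6π-oxa-electrocyclisation; with one ortho position blocked by Br the rearrangement can only go to the carbon between the two oxygens, which fixes the chromene regiochemistry.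

**Step 4**
Reactants: 5, 8-bromo-2,2-dimethyl-5-(triisopropylsilyloxy)-2H-chromene
Product: 6, [2,2-dimethyl-5-(triisopropylsilyloxy)-2H-chromen-8-yl]boronic acid
Conditions: n-BuLi, THF, −78 °C; B(OiPr)3, −78 → 0 °C; sat. aq NH4Cl; used crude
Reagents that add atoms: triisopropyl borate, CC(C)OB(OC(C)C)OC(C)C; water, O
Why: Br–Li exchange and borate trapping, then hydrolysis; the aryllithium is para to the OTIPS group so no silyl migration is possible, and the near-neutral work-up limits protodeboronation.

**Step 5**
Reactants: 7, 5,7-dihydroxy-4H-chromen-4-one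
Product: 8, 5,7-bis(triisopropylsilyloxy)-4H-chromen-4-one
Conditions: TIPSOTf (2.5 equiv), 2,6-lutidine, CH2Cl2, 0 °C → rt
Reagents that add atoms: triisopropylsilyl triflate, CC(C)[Si](OS(=O)(=O)C(F)(F)F)(C(C)C)C(C)C
Why: Phenol silylation; the triflate is reactive enough to cap the chelated 5-OH, which would otherwise bind Rh as a keto-phenolate chelate in step 6.

**Step 6 (key step)**
Reactants: 8, 5,7-bis(triisopropylsilyloxy)-4H-chromen-4-one; 6, the chromenyl boronic acid (1.8 equiv, two portions)
Product: 9, (2S)-2-[2,2-dimethyl-5-(triisopropylsilyloxy)-2H-chromen-8-yl]-5,7-bis(triisopropylsilyloxy)-2,3-dihydro-4H-chromen-4-one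
Conditions: [RhCl(C2H4)2]2 (2.5 mol %), (S)-MeO-F12-BIPHEP (5.5 mol %), aq KOH (10 mol %), degassed toluene/H2O 10:1, 35 °C
Reagents that add atoms: none (the C3 hydrogen comes from water)
Why: Hayashi–Miyaura Rh-catalysed asymmetric 1,4-addition of an arylboronic acid to a chromone, a known reaction class not yet tested on this ortho-alkoxy aryl/5,7-disilyloxy pair. The (S)-biaryl bisphosphine–Rh–aryl species should add to the chromone face corresponding to the one that gives (S)-3-arylcyclohexanones, which here is (2S). The electron-poor ligand allows a low temperature and near-neutral medium, which suppresses retro-oxa-Michael opening and protodeboronation.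

**Step 7**
Reactants: 9, the tris-TIPS flavanone
Product: 10, Sanggenone H, (2S)-5,7-dihydroxy-2-(5-hydroxy-2,2-dimethyl-2H-chromen-8-yl)-2,3-dihydro-4H-chromen-4-one
Conditions: TBAF/AcOH (1:1.1, 4 equiv), THF, 0 °C; pH 6 buffer work-up
Reagents that add atoms: none
Why: Fluoride cleavage of aryl silyl ethers; the acetic acid buffer keeps the freed phenols protonated, so the base-triggered ring-opening (chalcone or quinone-methide) that would racemise C2 is avoided, and the chromene alkene is untouched.

## Compound list
1 | 4-bromoresorcinol | Oc1ccc(Br)c(O)c1 | starting material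
2 | 2-bromo-5-(triisopropylsilyloxy)phenol | Oc1cc(O[Si](C(C)C)(C(C)C)C(C)C)ccc1Br | intermediate
3 | 3-chloro-3-methylbut-1-yne | CC(C)(Cl)C#C | starting material
4 | 1-bromo-2-[(2-methylbut-3-yn-2-yl)oxy]-4-(triisopropylsilyloxy)benzene | C#CC(C)(C)Oc1cc(O[Si](C(C)C)(C(C)C)C(C)C)ccc1Br | intermediate
5 | 8-bromo-2,2-dimethyl-5-(triisopropylsilyloxy)-2H-chromene | CC1(C)C=Cc2c(O[Si](C(C)C)(C(C)C)C(C)C)ccc(Br)c2O1 | intermediate
6 | [2,2-dimethyl-5-(triisopropylsilyloxy)-2H-chromen-8-yl]boronic acid | CC1(C)C=Cc2c(O[Si](C(C)C)(C(C)C)C(C)C)ccc(B(O)O)c2O1 | intermediate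
7 | 5,7-dihydroxy-4H-chromen-4-one | O=c1ccoc2cc(O)cc(O)c12 | starting material
8 | 5,7-bis(triisopropylsilyloxy)-4H-chromen-4-one | O=c1ccoc2cc(O[Si](C(C)C)(C(C)C)C(C)C)cc(O[Si](C(C)C)(C(C)C)C(C)C)c12 | intermediate
9 | (2S)-2-[2,2-dimethyl-5-(triisopropylsilyloxy)-2H-chromen-8-yl]-5,7-bis(triisopropylsilyloxy)chroman-4-one | CC1(C)C=Cc2c(O[Si](C(C)C)(C(C)C)C(C)C)ccc([C@@H]3CC(=O)c4c(O[Si](C(C)C)(C(C)C)C(C)C)cc(O[Si](C(C)C)(C(C)C)C(C)C)cc4O3)c2O1 | intermediate
10 | Sanggenone H, (2S) | CC1(C)C=Cc2c(O)ccc([C@@H]3CC(=O)c4c(O)cc(O)cc4O3)c2O1 | target

## Summary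
- Total steps: 7
- Longest linear sequence: 6 (steps 1, 2, 3, 4, 6, 7); the chromone branch is steps 5, 6, 7.

**Three steps most likely to fail, with fallbacks**

1. **Step 6 (Rh 1,4-addition).** The 5,7-dioxygenated chromone is a weak acceptor, the 2,4-dioxygenated boronic acid can protodeboronate, and ee or facial sense may differ from the model. Fallback: give up the C–C conjugate addition. Formylate bromide 5 (n-BuLi, DMF), run Claisen–Schmidt condensation with a 2-hydroxy-4,6-diprotected acetophenone, then close the chalcone by organocatalytic asymmetric oxa-Michael addition, or cyclise racemically and resolve by Rh/TsDPEN transfer-hydrogenation kinetic resolution.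

2. **Step 1 (regioselective monosilylation).** The wrong OH or both may be silylated. Fallback: fix regiochemistry by chelation instead. Start from 2,4-dihydroxybenzaldehyde, protect the non-chelated 4-OH, propargylate the 2-OH and run the Claisen to the 8-formylchromene, then Dakin oxidation, triflation and Miyaura borylation to reach the same aryl boron partner.

3. **Step 7 (global desilylation).** The free 4'-phenol para to the benzylic C2–O bond makes the flavanone prone to ring-opening and racemisation if any phenoxide forms. Fallback: change the protecting-group plan to MOM ethers on all three phenols through the same sequence, removed with TMSOTf/2,2'-bipyridyl then water (no fluoride, no base). This also requires a different regioselective mono-protection in step 1.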